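**Retrosynthetic overview**
- The target acid is released last from its 2-(trimethylsilyl)ethyl ester by fluoride. The enone C(=O)–C(sp2) bond comes from a thioester and an (E)-alkenylstannane under neutral Pd/Cu conditions.
- The thioester comes from an Evans imide. The aryl–CH2 bond is made by a B-alkyl Suzuki coupling of an ortho-iodophenol with the 9-BBN adduct of an (S)-2-methylbut-3-enoyl imide. The stereocentre is set by auxiliary-controlled α-methylation of a crotonyl imide dienolate.
- The (E)-4-hydroxy-3-methylbut-2-enyl arm comes from an allyl group by cross-metathesis with methacrolein and Luche reduction. The allyl group comes from O-allylation and Claisen rearrangement.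
- No ring is formed. The benzene ring is bought as 4-hydroxy-3-iodobenzoic acid, and the oxazolidinone ring is a bought auxiliary that is cleaved off again.

Assumption: the stereocentre of the target is read as (S) with both side-chain alkenes E, and the four starting materials and all reagents named are taken as commercially available.

**Step 1**
Reactants: 1 4-hydroxy-3-iodobenzoic acid
Product: 2 2-(trimethylsilyl)ethyl 4-hydroxy-3-iodobenzoate
Conditions: Me3SiCH2CH2OH (1.1 equiv), PPh3, DIAD, THF, 0 °C to rt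
Reagents that add atoms: 2-(trimethylsilyl)ethanol, C[Si](C)(C)CCO
Why: Mitsunobu esterification; the carboxylic acid is far more acidic than the phenol, so it is the pronucleophile alkylated by the alkoxyphosphonium ion and the phenol stays free.

**Step 2**
Reactants: 2 2-(trimethylsilyl)ethyl 4-hydroxy-3-iodobenzoate
Product: 3 2-(trimethylsilyl)ethyl 3-iodo-4-(prop-2-enyloxy)benzoate
Conditions: allyl bromide, K2CO3, acetone, 56 °C
Reagents that add atoms: allyl bromide (3-bromoprop-1-ene), C=CCBr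
Why: Williamson ether synthesis; the phenoxide is O-allylated by SN2 displacement on the allylic bromide.

**Step 3**
Reactants: 3 2-(trimethylsilyl)ethyl 3-iodo-4-(prop-2-enyloxy)benzoate
Product: 5 2-(trimethylsilyl)ethyl 4-hydroxy-3-iodo-5-(prop-2-enyl)benzoate, via ortho-dienone 4 (not isolated)
Conditions: PhNEt2, 190 °C, sealed tube, argon
Reagents that add atoms: none
Why: Aromatic Claisen rearrangement; the [3,3] shift can only end at the free ortho position (the other is blocked by iodine, the para by the ester), and the dienone tautomerises to the phenol.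

**Step 4**
Reactants: 5 2-(trimethylsilyl)ethyl 4-hydroxy-3-iodo-5-(prop-2-enyl)benzoate
Product: 6 2-(trimethylsilyl)ethyl 4-hydroxy-3-iodo-5-[(2E)-3-methyl-4-oxobut-2-enyl]benzoate
Conditions: methacrolein (8 equiv), second-generation Hoveyda–Grubbs catalyst RuCl2(H2IMes)(=CH-C6H4-2-OiPr) (5 mol%), 1,4-benzoquinone (10 mol%), CH2Cl2, 40 °C
Reagents that add atoms: methacrolein (2-methylprop-2-enal), CC(=C)C=O
Why: Olefin cross-metathesis of a terminal allyl arene with a 1,1-disubstituted enal that does not homodimerise gives the conjugated trisubstituted enal as the strongly preferred E isomer.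

**Step 5**
Reactants: 6 2-(trimethylsilyl)ethyl 4-hydroxy-3-iodo-5-[(2E)-3-methyl-4-oxobut-2-enyl]benzoate
Product: 7 2-(trimethylsilyl)ethyl 4-hydroxy-3-[(2E)-4-hydroxy-3-methylbut-2-enyl]-5-iodobenzoate
Conditions: NaBH4, CeCl3·7H2O, MeOH, −40 °C
Reagents that add atoms: none
Why: Luche reduction; cerium-activated borohydride gives fast 1,2-reduction of the enal, leaving the ester, the aryl iodide and the E geometry untouched.

**Step 6**
Reactants: 8 (4S)-4-benzyl-1,3-oxazolidin-2-one; 9 (2E)-but-2-enoyl chloride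
Product: 11 (4S)-4-benzyl-3-[(2E)-but-2-enoyl]-1,3-oxazolidin-2-one, via lithiated oxazolidinone 10 (not isolated)
Conditions: n-BuLi, THF, −78 °C; then 9, −78 to 0 °C
Reagents that add atoms: none
Why: N-acylation of the lithium oxazolidinide by the acid chloride (nucleophilic acyl substitution).

**Step 7**
Reactants: 11 (4S)-4-benzyl-3-[(2E)-but-2-enoyl]-1,3-oxazolidin-2-one
Product: 13 (4S)-4-benzyl-3-[(2S)-2-methylbut-3-enoyl]-1,3-oxazolidin-2-one, via sodium dienolate 12 (not isolated)
Conditions: NaN(SiMe3)2 (1.1 equiv), THF, −78 °C; then MeI (5 equiv), −78 °C; AcOH quench at −78 °C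
Reagents that add atoms: iodomethane, CI
Why: Evans auxiliary alkylation in its deconjugative form; γ-deprotonation gives the chelated Z dienolate, which is methylated at the α-carbon on the face opposite the benzyl group, setting the (2S) centre.

**Step 8**
Reactants: 13 (4S)-4-benzyl-3-[(2S)-2-methylbut-3-enoyl]-1,3-oxazolidin-2-one (1.5 equiv); 7 2-(trimethylsilyl)ethyl 4-hydroxy-3-[(2E)-4-hydroxy-3-methylbut-2-enyl]-5-iodobenzoate
Product: 15 2-(trimethylsilyl)ethyl 3-{(3S)-4-[(4S)-4-benzyl-2-oxo-1,3-oxazolidin-3-yl]-3-methyl-4-oxobutyl}-4-hydroxy-5-[(2E)-4-hydroxy-3-methylbut-2-enyl]benzoate, via alkylborane 14 (not isolated)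
Conditions: 13, 9-BBN, THF, 0 °C to rt; then 7, Pd(dppf)Cl2 (5 mol%), AsPh3, Cs2CO3, DMF/H2O, rt
Reagents that add atoms: none
Why: Anti-Markovnikov hydroboration of the terminal alkene followed by B-alkyl Suzuki–Miyaura coupling with the aryl iodide at room temperature; the stereocentre is not involved and the free phenol and alcohol tolerate the aqueous conditions.

**Step 9**
Reactants: 15 the coupled imide from step 8
Product: 16 2-(trimethylsilyl)ethyl 3-[(3S)-4-(ethylsulfanyl)-3-methyl-4-oxobutyl]-4-hydroxy-5-[(2E)-4-hydroxy-3-methylbut-2-enyl]benzoate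
Conditions: EtSH (5 equiv), n-BuLi (4 equiv), THF, 0 °C; aq. NH4Cl
Reagents that add atoms: ethanethiol (used as its lithium salt made in the flask), CCS
Why: Thiolate cleavage of the imide (nucleophilic acyl substitution at the exocyclic carbonyl) proceeds without epimerisation, and the electron-rich benzoate ester is far less electrophilic.

**Step 10**
Reactants: 17 2-methylbut-3-yn-2-ol
Product: 18 (3E)-2-methyl-4-(tributylstannyl)but-3-en-2-ol
Conditions: Bu3SnH (1.1 equiv), PdCl2(PPh3)2 (2 mol%), THF, 0 °C to rt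
Reagents that add atoms: tributyltin hydride, CCCC[SnH](CCCC)CCCC
Why: Palladium-catalysed hydrostannation is a syn addition that places tin on the unhindered terminal carbon, giving the E alkenylstannane.

**Step 11**
Reactants: 16 the S-ethyl thioester from step 9; 18 (3E)-2-methyl-4-(tributylstannyl)but-3-en-2-ol (1.5 equiv)
Product: 19 2-(trimethylsilyl)ethyl 4-hydroxy-3-[(2E)-4-hydroxy-3-methylbut-2-enyl]-5-[(3S,5E)-7-hydroxy-3,7-dimethyl-4-oxooct-5-enyl]benzoate
Conditions: Pd2(dba)3 (2.5 mol%), P(2-furyl)3 (20 mol%), CuOP(O)Ph2 (2 equiv), THF, 50 °C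
Reagents that add atoms: none
Why: Liebeskind–Srogl-type thioester–organostannane ketone synthesis; it runs under neutral conditions, so the alkene geometry is retained, the α-stereocentre is not epimerised, and the ester and free hydroxyl groups are tolerated.

**Step 12**
Reactants: 19 the 2-(trimethylsilyl)ethyl ester from step 11
Product: 20 4-hydroxy-3-[(2E)-4-hydroxy-3-methylbut-2-enyl]-5-[(3S,5E)-7-hydroxy-3,7-dimethyl-4-oxooct-5-enyl]benzoic acid (CNP0120226.2)
Conditions: tris(dimethylamino)sulfonium difluorotrimethylsilicate (4 equiv), DMF, 0 °C to rt; cold dilute aq. HCl to pH 3–4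
Reagents that add atoms: none
Why: Fluoride-induced β-elimination of the 2-(trimethylsilyl)ethyl ester frees the acid; the anhydrous fluoride is buffered by the acidic phenol, so the α-methyl ketone should not epimerise.

**Compound list**
1 | 4-hydroxy-3-iodobenzoic acid | OC(=O)c1ccc(O)c(I)c1 | starting material
2 | 2-(trimethylsilyl)ethyl 4-hydroxy-3-iodobenzoate | C[Si](C)(C)CCOC(=O)c1ccc(O)c(I)c1 | intermediate
3 | 2-(trimethylsilyl)ethyl 3-iodo-4-(prop-2-enyloxy)benzoate | C[Si](C)(C)CCOC(=O)c1ccc(OCC=C)c(I)c1 | intermediate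
4 | 2-(trimethylsilyl)ethyl 5-iodo-4-oxo-3-(prop-2-enyl)cyclohexa-1,5-diene-1-carboxylate (ortho-dienone, racemic at C-3) | C[Si](C)(C)CCOC(=O)C1=CC(CC=C)C(=O)C(I)=C1 | intermediate (not isolated)
5 | 2-(trimethylsilyl)ethyl 4-hydroxy-3-iodo-5-(prop-2-enyl)benzoate | C[Si](C)(C)CCOC(=O)c1cc(I)c(O)c(CC=C)c1 | intermediate
6 | 2-(trimethylsilyl)ethyl 4-hydroxy-3-iodo-5-[(2E)-3-methyl-4-oxobut-2-enyl]benzoate | C[Si](C)(C)CCOC(=O)c1cc(I)c(O)c(C/C=C(\C)C=O)c1 | intermediate
7 | 2-(trimethylsilyl)ethyl 4-hydroxy-3-[(2E)-4-hydroxy-3-methylbut-2-enyl]-5-iodobenzoate | C[Si](C)(C)CCOC(=O)c1cc(I)c(O)c(C/C=C(\C)CO)c1 | intermediate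
8 | (4S)-4-benzyl-1,3-oxazolidin-2-one | O=C1N[C@@H](Cc2ccccc2)CO1 | starting material
9 | (2E)-but-2-enoyl chloride | C/C=C/C(Cl)=O | starting material
10 | lithium (4S)-4-benzyl-2-oxo-1,3-oxazolidin-3-ide | [Li+].O=C1[N-][C@@H](Cc2ccccc2)CO1 | intermediate (not isolated)
11 | (4S)-4-benzyl-3-[(2E)-but-2-enoyl]-1,3-oxazolidin-2-one | C/C=C/C(=O)N1[C@@H](Cc2ccccc2)COC1=O | intermediate
12 | sodium (1Z)-1-[(4S)-4-benzyl-2-oxo-1,3-oxazolidin-3-yl]buta-1,3-dien-1-olate | [Na+].[O-]/C(=C\C=C)N1[C@@H](Cc2ccccc2)COC1=O | intermediate (not isolated)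
13 | (4S)-4-benzyl-3-[(2S)-2-methylbut-3-enoyl]-1,3-oxazolidin-2-one | C=C[C@H](C)C(=O)N1[C@@H](Cc2ccccc2)COC1=O | intermediate
14 | (4S)-4-benzyl-3-[(2S)-4-(9-borabicyclo[3.3.1]nonan-9-yl)-2-methylbutanoyl]-1,3-oxazolidin-2-one | C[C@@H](CCB1C2CCCC1CCC2)C(=O)N1[C@@H](Cc2ccccc2)COC1=O | intermediate (not isolated)
15 | 2-(trimethylsilyl)ethyl 3-{(3S)-4-[(4S)-4-benzyl-2-oxo-1,3-oxazolidin-3-yl]-3-methyl-4-oxobutyl}-4-hydroxy-5-[(2E)-4-hydroxy-3-methylbut-2-enyl]benzoate | C[Si](C)(C)CCOC(=O)c1cc(C/C=C(\C)CO)c(O)c(CC[C@H](C)C(=O)N2[C@@H](Cc3ccccc3)COC2=O)c1 | intermediate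
16 | 2-(trimethylsilyl)ethyl 3-[(3S)-4-(ethylsulfanyl)-3-methyl-4-oxobutyl]-4-hydroxy-5-[(2E)-4-hydroxy-3-methylbut-2-enyl]benzoate | C[Si](C)(C)CCOC(=O)c1cc(C/C=C(\C)CO)c(O)c(CC[C@H](C)C(=O)SCC)c1 | intermediate
17 | 2-methylbut-3-yn-2-ol | CC(C)(O)C#C | starting material
18 | (3E)-2-methyl-4-(tributylstannyl)but-3-en-2-ol | CCCC[Sn](CCCC)(CCCC)/C=C/C(C)(C)O | intermediate
19 | 2-(trimethylsilyl)ethyl 4-hydroxy-3-[(2E)-4-hydroxy-3-methylbut-2-enyl]-5-[(3S,5E)-7-hydroxy-3,7-dimethyl-4-oxooct-5-enyl]benzoate | C[Si](C)(C)CCOC(=O)c1cc(C/C=C(\C)CO)c(O)c(CC[C@H](C)C(=O)/C=C/C(C)(C)O)c1 | intermediate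
20 | 4-hydroxy-3-[(2E)-4-hydroxy-3-methylbut-2-enyl]-5-[(3S,5E)-7-hydroxy-3,7-dimethyl-4-oxooct-5-enyl]benzoic acid | C/C(=C\Cc1cc(C(=O)O)cc(CC[C@H](C)C(=O)/C=C/C(C)(C)O)c1O)CO | target

**Step count**
Total: 12 steps. Longest linear sequence: 9 steps (from 1 through steps 1, 2, 3, 4, 5, 8, 9, 11 and 12).

**The three steps most likely to fail**

Step 4, cross-metathesis with methacrolein on the free ortho-allyl phenol. The risks are allyl-to-propenyl isomerisation, slow turnover, and oxa-Michael closure of the enal onto the phenol. The fallback sets out from 5. Cross-metathesis with 2-methylbut-2-ene (second-generation Grubbs catalyst RuCl2(H2IMes)(PCy3)(=CHPh), neat, rt) gives the prenyl arene 2-(trimethylsilyl)ethyl 4-hydroxy-3-iodo-5-(3-methylbut-2-enyl)benzoate F1. Its E-methyl group is then oxidised with catalytic SeO2 and t-BuOOH in CH2Cl2, and any over-oxidised enal is taken back with NaBH4. This comes back to the route at 7 and never passes through the enal 6 as an isolated compound.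

Step 8, B-alkyl Suzuki coupling. The risks are slow oxidative addition next to the phenoxide and hydrolysis of the imide by aqueous carbonate. The fallback sets out from 13 and uses 7 unchanged. Radical anti-Markovnikov hydrobromination of 13 (HBr, dibenzoyl peroxide, hexane, 0 °C) gives the primary bromide (4S)-4-benzyl-3-[(2S)-4-bromo-2-methylbutanoyl]-1,3-oxazolidin-2-one F2. F2 is joined to the aryl iodide 7 by a base-free nickel-catalysed reductive cross-electrophile coupling (NiI2, 4,4'-di-tert-butyl-2,2'-bipyridine, Zn dust, NaI, DMPU, 60 °C). This comes back to the route at 15.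

Step 11, thioester–stannane ketone synthesis. The risks are sluggish reaction of the α-branched S-ethyl thioester and of the hydroxylated stannane, and protodestannylation. The fallback sets out from 16. Fukuyama coupling with CH2=CHZnBr (excess, PdCl2(PPh3)2, THF/toluene, rt) gives the vinyl ketone 2-(trimethylsilyl)ethyl 4-hydroxy-3-[(2E)-4-hydroxy-3-methylbut-2-enyl]-5-[(3S)-3-methyl-4-oxohex-5-enyl]benzoate F3. The enone is then completed by cross-metathesis with excess 2-methylbut-3-en-2-ol (second-generation Hoveyda–Grubbs catalyst, CH2Cl2, 40 °C), which gives the E enone and leaves the trisubstituted alkene alone. This comes back to the route at 19.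

**Further compounds**
F1 | step 4 | 2-(trimethylsilyl)ethyl 4-hydroxy-3-iodo-5-(3-methylbut-2-enyl)benzoate | C[Si](C)(C)CCOC(=O)c1cc(I)c(O)c(CC=C(C)C)c1
F2 | step 8 | (4S)-4-benzyl-3-[(2S)-4-bromo-2-methylbutanoyl]-1,3-oxazolidin-2-one | C[C@@H](CCBr)C(=O)N1[C@@H](Cc2ccccc2)COC1=O
F3 | step 11 | 2-(trimethylsilyl)ethyl 4-hydroxy-3-[(2E)-4-hydroxy-3-methylbut-2-enyl]-5-[(3S)-3-methyl-4-oxohex-5-enyl]benzoate | C[Si](C)(C)CCOC(=O)c1cc(C/C=C(\C)CO)c(O)c(CC[C@H](C)C(=O)C=C)c1
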